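## Retrosynthetic overview

1. Target 22 is epicatechin-(4β→8)-epicatechin-(4β→6)-epicatechin. Both interflavan bonds (C4–C8 and C4–C6) are cut as Friedel–Crafts bonds, giving an upper C4 electrophile 7 and a C8-blocked lower nucleophile 5 (both from (−)-epicatechin) and a central unit 18 at the flavan-3,4-diol oxidation level.
2. Ring C of the central unit is built from achiral pieces. C2–C3 and C4–C4a form together by a Mukaiyama–Prins addition/Friedel–Crafts closure (formal [4+2], oxa-Povarov type) between the aryl oxocarbenium ion of acetal ester 15 and the symmetric enediol ether 10.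
3. Enabling feature: in the central unit O1 sits on a phloroglucinol-type ring A, so C4a (ortho to O1, ortho and para to the C5 and C7 oxygens) is a strong arene nucleophile. C2 carries the catechol ring B, which stabilises an O1=C2 oxocarbenium ion. C3 and C4 are a vicinal pair bearing O and an acid-labile benzylic bond, that is, an enediol C3=C4 whose C4–O bond is later exchanged for the C4–C6 bond.
4. Order: ring C of the central unit (step 7), then the lower interflavan bond C4–C6 (step 8), then the upper interflavan bond C4–C8 (step 9), then hydrogenolysis of all benzyl ethers and the C–Br bond (step 10).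

Key step: step 7

Remark: the enantiomer of the squaramide that gives the 2R series in step 7 has to be chosen by experiment; the sense is assigned by comparing 20 with a sample made from 7 and 5.

## Route

Step 1
Reactants: 1 (−)-epicatechin; 2 benzyl bromide
Product: 3 5,7,3',4'-tetra-O-benzyl-(−)-epicatechin
Conditions: BnBr (4.4 equiv), K2CO3, DMF, 0 °C → rt
Reagents that add atoms: benzyl bromide (2), BrCc1ccccc1
Why: Williamson etherification; K2CO3 deprotonates only the four phenols, so the secondary 3-OH should stay free and no stereocenter is touched.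

Step 2
Reactants: 3 5,7,3',4'-tetra-O-benzyl-(−)-epicatechin; 4 N-bromosuccinimide
Product: 5 8-bromo-5,7,3',4'-tetra-O-benzyl-(−)-epicatechin
Conditions: NBS (1.0 equiv), CH2Cl2, −78 °C → rt
Reagents that add atoms: N-bromosuccinimide (4), O=C1CCC(=O)N1Br
Why: Electrophilic aromatic bromination; C8 is the most reactive position of ring A in the tetrabenzyl ether, and the bromine then blocks C8 until it is removed in step 10.

Step 3
Reactants: 3 5,7,3',4'-tetra-O-benzyl-(−)-epicatechin; 6 2-ethoxyethanol
Product: 7 5,7,3',4'-tetra-O-benzyl-4β-(2-ethoxyethoxy)-(−)-epicatechin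
Conditions: DDQ (2 equiv), 2-ethoxyethanol (5 equiv), CH2Cl2, rt
Reagents that add atoms: 2-ethoxyethanol (6), CCOCCO
Why: Benzylic oxidation by hydride abstraction (DDQ) gives the ring A-stabilised C4 cation, which the alcohol should trap trans to the 3-OH (4β), as is established for benzylated flavan-3-ols.

Step 4
Reactants: 8 (tert-butyldimethylsilyloxy)acetaldehyde; 9 tert-butyldimethylsilyl triflate
Product: 10 (Z)-1,2-bis(tert-butyldimethylsilyloxy)ethene
Conditions: TBSOTf (1.1 equiv), Et3N, CH2Cl2, 0 °C → rt
Reagents that add atoms: tert-butyldimethylsilyl triflate (9), CC(C)(C)[Si](C)(C)OS(=O)(=O)C(F)(F)F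
Why: Silyl enol ether formation by soft enolisation of the α-silyloxy aldehyde; the Z isomer should predominate, and because both alkene carbons carry the same group no regiochemical question can arise in step 7.

Step 5
Reactants: 11 3,4-bis(benzyloxy)benzaldehyde; 12 pivaloyl chloride
Product: 13 chloro[3,4-bis(benzyloxy)phenyl]methyl pivalate (racemic)
Conditions: PivCl (1.2 equiv), ZnCl2 (2 mol%), CH2Cl2, −10 °C → rt; used crude
Reagents that add atoms: pivaloyl chloride (12), CC(C)(C)C(=O)Cl
Why: ZnCl2-catalysed addition of an acyl chloride across the aldehyde C=O (1-chloroalkyl ester formation); the new centre is racemic and is destroyed in step 7.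

Step 6
Reactants: 13 chloro[3,4-bis(benzyloxy)phenyl]methyl pivalate; 14 3,5-bis(benzyloxy)phenol
Product: 15 [3,5-bis(benzyloxy)phenoxy][3,4-bis(benzyloxy)phenyl]methyl pivalate (racemic)
Conditions: Cs2CO3, DMF, 0 °C; filtration through basic alumina
Reagents that add atoms: none
Why: O-alkylation of the cesium phenoxide by the α-chloroalkyl ester (acyloxyalkylation of a phenol); the polar aprotic medium should favour O- over C-alkylation and the hindered pivalate should resist acyl transfer.

Step 7
Reactants: 15 [3,5-bis(benzyloxy)phenoxy][3,4-bis(benzyloxy)phenyl]methyl pivalate; 10 (Z)-1,2-bis(tert-butyldimethylsilyloxy)ethene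
Product: 18 (2R)-2,3-cis-3,4-trans-5,7-bis(benzyloxy)-2-[3,4-bis(benzyloxy)phenyl]-3,4-bis(tert-butyldimethylsilyloxy)chroman, via oxocarbenium triflate 16 (not isolated), via silyloxycarbenium ion 17 (not isolated)
Conditions: 10 (2.5 equiv), TBSOTf (20 mol%), chiral tert-leucine-derived 2-arylpyrrolidine amide squaramide (10 mol%), MTBE–CH2Cl2, 4 Å molecular sieves, −78 °C; Et3N quench
Reagents that add atoms: none
Why: Proposed new method: TBSOTf, made more Lewis acidic by the squaramide, should silylate the pivalate carbonyl of 15 and expel the silyl ester to give the (E)-aryl oxocarbenium ion 16 (the carboxylate is the only competent leaving group, so O1 stays on C2); enediol ether 10 then adds through C3 in an open antiperiplanar Mukaiyama–Prins transition state to form C2–C3 and the silyloxycarbenium ion 17, whose C4 is attacked by C4a of ring A, and loss of the C4a proton (as TfOH, which returns TBSOTf and pivalic acid) gives 18. The closest known reactions are the Lewis-acid-promoted annulation of aryl oxocarbenium ions with alkenes to chromans (oxa-Povarov reaction, a Prins addition followed by Friedel–Crafts closure), the syn-selective Mukaiyama addition of enol silanes to acetals, and hydrogen-bond-donor/silyl triflate ion-pair catalysis of enantioselective additions to acetal-derived oxocarbenium ions; their combination on an α-aryloxybenzyl ester with an enediol ether is the new element. Ring C closes as a six-membered ring by a 6-exo-trig Friedel–Crafts attack on the C4=O+ bond, so that overall the C4a=C8a–O1=C2 heterodiene and the C3=C4 alkene combine in a formal [4+2]. C2 is set by the catalyst (the squaramide-bound triflate shields one face of 16), C3 is set relative to C2 by the antiperiplanar transition state with the hydrogen of C3 in the crowded sector between O1 and the aryl group (syn adduct = 2,3-cis; an endo [4+2] transition state leads to the same isomer), and C4 should close trans to the 3-silyloxy group but is re-ionised in step 8, so its configuration is immaterial. The step needs capture of 16 by 10 in preference to the arene rings (secured by the higher π-nucleophilicity and the excess of 10), regiocontrol within 10 (secured by its symmetry) and a single site of closure (the two ortho positions of the phenoxy ring are equivalent).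

Step 8
Reactants: 18 (2R)-2,3-cis-3,4-trans-5,7-bis(benzyloxy)-2-[3,4-bis(benzyloxy)phenyl]-3,4-bis(tert-butyldimethylsilyloxy)chroman; 5 8-bromo-5,7,3',4'-tetra-O-benzyl-(−)-epicatechin
Product: 20 5,7,3',4'-tetra-O-benzylepicatechin-(4β→6)-8-bromo-5,7,3',4'-tetra-O-benzylepicatechin, via 3-O-TBS dimer 19 (not isolated)
Conditions: 5 (3 equiv), TMSOTf (0.3 equiv), CH2Cl2, −78 → −40 °C; Et3N; then TBAF, AcOH, THF, rt
Reagents that add atoms: none
Why: Lewis-acid ionisation of the benzylic C4–OSi bond gives the ring A-stabilised C4 cation (as with 4-alkoxyflavans), which C6 of 5 (C8 blocked) should attack in a Friedel–Crafts alkylation anti to the 3-silyloxy and 2-aryl groups to set 4β, after which fluoride cleaves the remaining silyl ether; any material of the 2S series from step 7 becomes a diastereomer here and is removed by chromatography.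

Step 9
Reactants: 20 5,7,3',4'-tetra-O-benzylepicatechin-(4β→6)-8-bromo-5,7,3',4'-tetra-O-benzylepicatechin; 7 5,7,3',4'-tetra-O-benzyl-4β-(2-ethoxyethoxy)-(−)-epicatechin
Product: 21 5,7,3',4'-tetra-O-benzylepicatechin-(4β→8)-5,7,3',4'-tetra-O-benzylepicatechin-(4β→6)-8-bromo-5,7,3',4'-tetra-O-benzylepicatechin
Conditions: 7 added slowly to 20 (1.5 equiv), TMSOTf (0.2 equiv), CH2Cl2, −78 °C; Et3N quench
Reagents that add atoms: none
Why: Friedel–Crafts interflavan coupling of a 4-alkoxyflavan; the C4 cation from 7 should be attacked anti to its 3-OH (4β) by C8 of the central unit, the intrinsically preferred ring A position (its C6 lies between two benzyloxy groups and the lower unit has no free position).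

Step 10
Reactants: 21 5,7,3',4'-tetra-O-benzylepicatechin-(4β→8)-5,7,3',4'-tetra-O-benzylepicatechin-(4β→6)-8-bromo-5,7,3',4'-tetra-O-benzylepicatechin
Product: 22 epicatechin-(4β→8)-epicatechin-(4β→6)-epicatechin (CNP0178679.3)
Conditions: H2 (1 atm), Pd(OH)2/C, Et3N, THF/MeOH/H2O, rt
Reagents that add atoms: none
Why: Hydrogenolysis of the twelve benzyl ethers and hydrodebromination of the aryl bromide (Et3N takes up HBr); no stereocenter is affected.

## Compound list

1 | (−)-epicatechin | O[C@@H]1Cc2c(O)cc(O)cc2O[C@@H]1c1ccc(O)c(O)c1 | starting material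
2 | benzyl bromide | BrCc1ccccc1 | starting material
3 | 5,7,3',4'-tetra-O-benzyl-(−)-epicatechin | O[C@@H]1Cc2c(OCc3ccccc3)cc(OCc3ccccc3)cc2O[C@@H]1c1ccc(OCc2ccccc2)c(OCc2ccccc2)c1 | intermediate
4 | N-bromosuccinimide | O=C1CCC(=O)N1Br | starting material
5 | 8-bromo-5,7,3',4'-tetra-O-benzyl-(−)-epicatechin | O[C@@H]1Cc2c(OCc3ccccc3)cc(OCc3ccccc3)c(Br)c2O[C@@H]1c1ccc(OCc2ccccc2)c(OCc2ccccc2)c1 | intermediate
6 | 2-ethoxyethanol | CCOCCO | starting material
7 | 5,7,3',4'-tetra-O-benzyl-4β-(2-ethoxyethoxy)-(−)-epicatechin (4-alkoxy group trans to 3-OH) | O[C@@H]1[C@@H](OCCOCC)c2c(OCc3ccccc3)cc(OCc3ccccc3)cc2O[C@@H]1c1ccc(OCc2ccccc2)c(OCc2ccccc2)c1 | intermediate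
8 | (tert-butyldimethylsilyloxy)acetaldehyde | CC(C)(C)[Si](C)(C)OCC=O | starting material
9 | tert-butyldimethylsilyl triflate | CC(C)(C)[Si](C)(C)OS(=O)(=O)C(F)(F)F | starting material
10 | (Z)-1,2-bis(tert-butyldimethylsilyloxy)ethene | CC(C)(C)[Si](C)(C)O/C=C\O[Si](C)(C)C(C)(C)C | intermediate
11 | 3,4-bis(benzyloxy)benzaldehyde | O=Cc1ccc(OCc2ccccc2)c(OCc2ccccc2)c1 | starting material
12 | pivaloyl chloride | CC(C)(C)C(=O)Cl | starting material
13 | chloro[3,4-bis(benzyloxy)phenyl]methyl pivalate (racemic) | CC(C)(C)C(=O)OC(Cl)c1ccc(OCc2ccccc2)c(OCc2ccccc2)c1 | intermediate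
14 | 3,5-bis(benzyloxy)phenol | Oc1cc(OCc2ccccc2)cc(OCc2ccccc2)c1 | starting material
15 | [3,5-bis(benzyloxy)phenoxy][3,4-bis(benzyloxy)phenyl]methyl pivalate (racemic) | CC(C)(C)C(=O)OC(Oc1cc(OCc2ccccc2)cc(OCc2ccccc2)c1)c1ccc(OCc2ccccc2)c(OCc2ccccc2)c1 | intermediate
16 | (E)-[3,5-bis(benzyloxy)phenyl][3,4-bis(benzyloxy)benzylidene]oxonium triflate | O(Cc1ccccc1)c1ccc(/C=[O+]/c2cc(OCc3ccccc3)cc(OCc3ccccc3)c2)cc1OCc1ccccc1.[O-]S(=O)(=O)C(F)(F)F | intermediate
17 | open-chain syn adduct, O-silylated aldehyde (silyloxycarbenium triflate) with C2 and C3 configured as in 18 | c1ccccc1COc1cc(OCc2ccccc2)cc(c1)O[C@H](c1ccc(OCc2ccccc2)c(OCc2ccccc2)c1)[C@H](O[Si](C)(C)C(C)(C)C)C=[O+][Si](C)(C)C(C)(C)C.[O-]S(=O)(=O)C(F)(F)F | intermediate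
18 | (2R)-5,7-bis(benzyloxy)-2-[3,4-bis(benzyloxy)phenyl]-3,4-bis(tert-butyldimethylsilyloxy)chroman, 2α-aryl, 3α-OTBS, 4β-OTBS (2,3-cis, 3,4-trans; a 4α epimer would converge in step 8) | c1ccccc1COc1cc(OCc2ccccc2)c2c(c1)O[C@H](c1ccc(OCc3ccccc3)c(OCc3ccccc3)c1)[C@H](O[Si](C)(C)C(C)(C)C)[C@H]2O[Si](C)(C)C(C)(C)C | intermediate
19 | 3-O-TBS-5,7,3',4'-tetra-O-benzylepicatechin-(4β→6)-8-bromo-5,7,3',4'-tetra-O-benzylepicatechin | c1ccccc1COc1cc(OCc2ccccc2)c2c(c1)O[C@H](c1ccc(OCc3ccccc3)c(OCc3ccccc3)c1)[C@H](O[Si](C)(C)C(C)(C)C)[C@H]2c1c(OCc2ccccc2)c(Br)c2c(c1OCc1ccccc1)C[C@@H](O)[C@@H](c1ccc(OCc3ccccc3)c(OCc3ccccc3)c1)O2 | intermediate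
20 | 5,7,3',4'-tetra-O-benzylepicatechin-(4β→6)-8-bromo-5,7,3',4'-tetra-O-benzylepicatechin (both 3-OH free) | c1ccccc1COc1cc(OCc2ccccc2)c2c(c1)O[C@H](c1ccc(OCc3ccccc3)c(OCc3ccccc3)c1)[C@H](O)[C@H]2c1c(OCc2ccccc2)c(Br)c2c(c1OCc1ccccc1)C[C@@H](O)[C@@H](c1ccc(OCc3ccccc3)c(OCc3ccccc3)c1)O2 | intermediate
21 | dodeca-O-benzyl-8-bromo trimer: tetra-O-benzylepicatechin-(4β→8)-tetra-O-benzylepicatechin-(4β→6)-8-bromo-tetra-O-benzylepicatechin (three 3-OH free) | c1ccccc1COc1cc(OCc2ccccc2)c2c(c1)O[C@H](c1ccc(OCc3ccccc3)c(OCc3ccccc3)c1)[C@H](O)[C@H]2c1c(OCc2ccccc2)cc(OCc2ccccc2)c2c1O[C@H](c1ccc(OCc3ccccc3)c(OCc3ccccc3)c1)[C@H](O)[C@H]2c1c(OCc2ccccc2)c(Br)c2c(c1OCc1ccccc1)C[C@@H](O)[C@@H](c1ccc(OCc3ccccc3)c(OCc3ccccc3)c1)O2 | intermediate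
22 | epicatechin-(4β→8)-epicatechin-(4β→6)-epicatechin | Oc1cc(O)c2c(c1)O[C@H](c1ccc(O)c(O)c1)[C@H](O)[C@H]2c1c(O)cc(O)c2c1O[C@H](c1ccc(O)c(O)c1)[C@H](O)[C@H]2c1c(O)cc2c(c1O)C[C@@H](O)[C@@H](c1ccc(O)c(O)c1)O2 | target

## Step count and risks

Total step count: 10. Longest linear sequence: 6 steps (5, 6, 7, 8, 9, 10, from aldehyde 11).

Step 7 (proposed new method). The oxocarbenium ion may be captured by arene rings instead of by 10, leading to oligomers. The open transition state may give low syn (2,3-cis) selectivity, the catalyst may give poor facial control, and the product may ionise prematurely at C4. The fallback uses known chemistry and takes the central unit from the chiral pool. Electrophile 7 is coupled with the C8-blocked nucleophile 5 (3 equiv) under TMSOTf in CH2Cl2 at −78 °C; the C4 cation is attacked by C6 of 5 anti to the 3-OH. The fallback sets out from 7 and 5 and comes back to the route at 20; no compound outside the list is made (F0).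

Step 6. The ambident phloroglucinol-type phenoxide may be alkylated at carbon, the pivaloyl group may transfer to the phenoxide, chloro ester 13 may revert to the aldehyde, and 15 may ionise during isolation. The fallback replaces the acyloxy acetal by a benzotriazole N,O-acetal. Aldehyde 11, benzotriazole and SOCl2 in CH2Cl2 give 1-{chloro[3,4-bis(benzyloxy)phenyl]methyl}-1H-benzotriazole F1. Displacement of chloride by the sodium salt of 14 (NaH, THF) gives 1-{[3,5-bis(benzyloxy)phenoxy][3,4-bis(benzyloxy)phenyl]methyl}-1H-benzotriazole F2. F2 is then used in place of 15 under the conditions of step 7, where N-silylation makes benzotriazole the leaving group and gives the same ion 16. The fallback sets out from 11 and 14 and comes back to the route at 18.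

Step 8. Ionisation of the silyl ether may be sluggish, the C4 cation may self-condense with ring A of a second molecule of 18, and attack on the hindered C6 of 5 may be too slow. The fallback changes from oxygen/Lewis-acid activation to sulfur/thiophile activation. Compound 18 is treated with benzyl mercaptan and TMSOTf (cat.) in CH2Cl2 at −78 °C to give 4β-benzylthio-5,7,3',4'-tetra-O-benzyl-3-O-TBS-epicatechin F3; the small, soft thiol captures the cation anti to the 3-silyloxy group. F3 is then activated with AgBF4 in THF in the presence of 5 (a known thiophilic interflavan coupling) and the crude product is desilylated with TBAF. The fallback sets out from 18 and comes back to the route at 20.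

## Further compounds

F0 | step 7 | none | none
F1 | step 6 | 1-{chloro[3,4-bis(benzyloxy)phenyl]methyl}-1H-benzotriazole (racemic) | ClC(n1nnc2ccccc21)c1ccc(OCc2ccccc2)c(OCc2ccccc2)c1
F2 | step 6 | 1-{[3,5-bis(benzyloxy)phenoxy][3,4-bis(benzyloxy)phenyl]methyl}-1H-benzotriazole (racemic) | C(Oc1cc(OCc2ccccc2)cc(OCc2ccccc2)c1)(n1nnc2ccccc21)c1ccc(OCc2ccccc2)c(OCc2ccccc2)c1
F3 | step 8 | 4β-benzylthio-5,7,3',4'-tetra-O-benzyl-3-O-(tert-butyldimethylsilyl)epicatechin | c1ccccc1COc1cc(OCc2ccccc2)c2c(c1)O[C@H](c1ccc(OCc3ccccc3)c(OCc3ccccc3)c1)[C@H](O[Si](C)(C)C(C)(C)C)[C@H]2SCc1ccccc1
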